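**Plan** (labdane numbering: ring A = C1–C5, C10; ring B = C5–C10; C11–C16 = side chain and imide; C17 = exocyclic CH2; C18 = CH2OH; C19, C20 = methyls on C4, C10; α = face opposite C20)
1. Retrosynthetic cuts, in order: imide C–N bonds and C12–C13 (aldol); C8=C17 (Wittig); C2–Cl (C–H chlorination); a temporary nitro group on C5; ring B at C5–C6 and C8–C9; C9=C11 (Wittig); C4–C18 and the two methyls.
2. Forward: ring A first (β-keto ester → bicyclic keto lactone → C5 nitro group → enoate arm on C10), then ring B in one flask from acrolein, then denitration, chlorination, methylenation and the imide side chain.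
3. Enabling feature: in ring B, C5 and C9 sit 1,3 to each other across the quaternary C10, and C6–C7–C8 is a bare three-carbon unit; acrolein supplies it, its CH2= end (C6) accepting the C5 nitronate and its CHO carbon (C8), as an acyl anion, adding to C9 of the enoate; the C8 ketone later becomes C8=C17.
4. Stereochemistry: C10 by asymmetric phase-transfer methylation; C4 by lactonisation-gated hydroxymethylation; C5 by hydrogen delivery anti to the axial C19/C20 methyls on denitration (both nitro epimers converge); C9 by equilibration next to the C8 ketone; C2 by equatorial chlorine transfer; C12/C13 by an Evans syn-aldol with the (R)-auxiliary.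

Key step: step 9

Remark: the C5 nitro group is a removable activating group, so compounds 7–13 are carried as mixtures of nitro epimers; this has no consequence for the final configuration.

Step 1
Reactants: 1 methyl 2-oxocyclohexane-1-carboxylate
Product: 2 methyl (S)-1-methyl-2-oxocyclohexane-1-carboxylate
Conditions: MeI, O-allyl-N-(9-anthracenylmethyl)cinchonidinium bromide (10 mol%), CsOH·H2O, toluene, −40 °C
Reagents that add atoms: methyl iodide, CI
Why: Asymmetric phase-transfer C-alkylation of a cyclic β-keto ester, in which the chiral ammonium cation shields one face of the enolate so that methylation should set the C10 quaternary centre (the pseudoenantiomeric cinchoninium salt would be used if the sense proved opposite).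

Step 2
Reactants: 2 methyl (S)-1-methyl-2-oxocyclohexane-1-carboxylate
Product: 3 methyl (1S)-1,3-dimethyl-2-oxocyclohexane-1-carboxylate (both C3 epimers)
Conditions: LiN(i-Pr)2, THF, −78 °C; MeI, −78 to 0 °C
Reagents that add atoms: methyl iodide, CI
Why: Kinetic enolate alkylation (SN2), possible only at the CH2 next to the ketone because the other α-carbon is quaternary; the new centre is re-enolised in step 3, so its configuration does not matter.

Step 3
Reactants: 3 methyl (1S)-1,3-dimethyl-2-oxocyclohexane-1-carboxylate
Product: 5 (1S,5S)-1,5-dimethyl-3-oxabicyclo[3.3.1]nonane-2,9-dione (bicyclic keto lactone), via hydroxymethyl keto ester 4 (not isolated)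
Conditions: LiN(i-Pr)2, THF, −78 °C; CH2O (gas, from cracked paraformaldehyde); −78 to 0 °C
Reagents that add atoms: formaldehyde, C=O
Why: Aldol addition of the tetrasubstituted enolate to formaldehyde followed by lactonisation, in which only the adduct with the alkoxide cis to the ester can close the δ-lactone while the trans adduct can revert by retro-aldol, so C4 should be funnelled to the cis relationship with C10 (axial attack syn to the small axial ester favours the same isomer).

Step 4
Reactants: 5 (1S,5S)-1,5-dimethyl-3-oxabicyclo[3.3.1]nonane-2,9-dione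
Product: 6 (1S,5R)-9-(hydroxyimino)-1,5-dimethyl-3-oxabicyclo[3.3.1]nonan-2-one
Conditions: NH2OH·HCl, NaOAc, EtOH, 60 °C
Reagents that add atoms: hydroxylamine hydrochloride, NO.Cl
Why: Oxime condensation at the bridging ketone, which is tied back in the bicyclic frame and therefore still accessible; the acetate buffer should keep the oxime oxygen from attacking the neighbouring lactone carbonyl.

Step 5
Reactants: 6 (1S,5R)-9-(hydroxyimino)-1,5-dimethyl-3-oxabicyclo[3.3.1]nonan-2-one
Product: 7 (1S,5R)-1,5-dimethyl-9-nitro-3-oxabicyclo[3.3.1]nonan-2-one (nitro epimers)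
Conditions: NaBO3·4H2O, AcOH, 55 °C
Reagents that add atoms: sodium perborate tetrahydrate, [Na+].[O-]OB=O.O.O.O.O
Why: Peroxide oxidation of a ketoxime to the secondary nitroalkane (N-oxidation to the nitronic acid, then tautomerisation), which installs the acidifying group on C5.

Step 6
Reactants: 7 (1S,5R)-1,5-dimethyl-9-nitro-3-oxabicyclo[3.3.1]nonan-2-one
Product: 8 (1S,5R)-1,5-dimethyl-9-nitro-3-oxabicyclo[3.3.1]nonan-2-ol (lactol, anomers)
Conditions: i-Bu2AlH, CH2Cl2, −78 °C; aqueous potassium sodium tartrate
Reagents that add atoms: none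
Why: Half-reduction of the lactone to the lactol through the aluminium hemiacetal, which is stable at −78 °C; the nitro group is not reduced under these conditions.

Step 7
Reactants: 8 (1S,5R)-1,5-dimethyl-9-nitro-3-oxabicyclo[3.3.1]nonan-2-ol
Product: 9 methyl (E)-3-[(1R,3R)-3-(hydroxymethyl)-1,3-dimethyl-2-nitrocyclohexyl]prop-2-enoate
Conditions: Ph3P=CHCO2Me, toluene, 90 °C
Reagents that add atoms: methyl (triphenylphosphoranylidene)acetate, COC(=O)C=P(c1ccccc1)(c1ccccc1)c1ccccc1
Why: Wittig olefination of the open hydroxy-aldehyde form of the lactol with a stabilised ylide, which is (E)-selective, builds C11–C12 on C9 and frees the C18 hydroxyl.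

Step 8
Reactants: 9 methyl (E)-3-[(1R,3R)-3-(hydroxymethyl)-1,3-dimethyl-2-nitrocyclohexyl]prop-2-enoate
Product: 10 methyl (E)-3-[(1R,3R)-3-[(tert-butyldimethylsilyloxy)methyl]-1,3-dimethyl-2-nitrocyclohexyl]prop-2-enoate
Conditions: TBSCl, imidazole, DMF, rt
Reagents that add atoms: tert-butyldimethylsilyl chloride, CC(C)(C)[Si](C)(C)Cl
Why: Silylation of the primary neopentyl alcohol, which blocks its oxa-Michael addition to the enoate under the basic conditions of step 9.

Step 9
Reactants: 10 methyl (E)-3-[(1R,3R)-3-[(tert-butyldimethylsilyloxy)methyl]-1,3-dimethyl-2-nitrocyclohexyl]prop-2-enoate; 11 acrolein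
Product: 13 methyl 18-(tert-butyldimethylsilyloxy)-5-nitro-8-oxo-13,14,15,16,17-pentanorlabdan-12-oate (C4 and C10 as in the target, mixture at C5 and C9), via nitro aldehyde 12 (not isolated)
Conditions: acrolein (1.05 equiv), DBU (0.3 equiv), MeCN, 0 °C to rt; then 2-(pentafluorophenyl)-6,7-dihydro-5H-pyrrolo[2,1-c][1,2,4]triazol-2-ium tetrafluoroborate (0.2 equiv), 40 °C
Reagents that add atoms: none
Why: Proposed new method: DBU forms the C5 nitronate of 10, which adds in a Michael reaction to C6 of acrolein to give aldehyde 12, and the triazolylidene carbene then turns the aldehyde carbon C8 into an acyl-anion equivalent (Breslow intermediate) that adds to C9, the β-carbon of the enoate, before proton transfer releases the catalyst (intramolecular Stetter reaction). The closest known reaction types are the amidine-catalysed Michael addition of secondary nitroalkanes to enals, the carbene-catalysed cyclisation of oxo-enoates to 2-(alkoxycarbonylmethyl)cycloalkanones, and one-flask oxa-Michael/Stetter annulations; new is their union into a [3+3] carbocycle synthesis at a nitronate carbon flanked by two quaternary centres. Ring B closes in the 6-exo-trig mode at C9, and the quaternary carbons C5 and C10 in the tether should favour the folded conformer (gem-dialkyl effect). Of the two new stereocentres, C5 needs no control because its nitro group is later removed through a planar radical, and C9 lies α to the new C8 ketone and is set by equilibration in step 10. The step needs carbon- rather than oxygen-alkylation of the nitronate and acyl-anion addition rather than enolate chemistry of 12: addition of the nitronate oxygen to its own enoate is reversible whereas C–C bond formation with acrolein is not, and the carbene precatalyst is added only after acrolein is consumed so that free enal does not intercept it.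

Step 10
Reactants: 13 methyl 18-(tert-butyldimethylsilyloxy)-5-nitro-8-oxo-13,14,15,16,17-pentanorlabdan-12-oate
Product: 14 methyl 18-(tert-butyldimethylsilyloxy)-8-oxo-13,14,15,16,17-pentanorlabdan-12-oate (5α-H, 9α-H, trans-decalin)
Conditions: Bu3SnH, AIBN (cat.), toluene, 110 °C; then DBU (cat.), CH2Cl2, rt
Reagents that add atoms: none
Why: Radical denitration of a tertiary nitroalkane (tin radical adds to the nitro oxygen, C–N scission gives the C5 radical), where hydrogen transfer to the planar ring-fusion radical from the α-face, anti to the axial C19 and C20 methyls, should give the trans-decalin from either nitro epimer; DBU then equilibrates C9 to the equatorial side chain.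

Step 11
Reactants: 14 methyl 18-(tert-butyldimethylsilyloxy)-8-oxo-13,14,15,16,17-pentanorlabdan-12-oate
Product: 15 methyl 2α-chloro-18-(tert-butyldimethylsilyloxy)-8-oxo-13,14,15,16,17-pentanorlabdan-12-oate
Conditions: N-chloro-N-tert-butyl-3,5-bis(trifluoromethyl)benzamide, Cs2CO3, benzene, visible light, 55 °C
Reagents that add atoms: N-chloro-N-tert-butyl-3,5-bis(trifluoromethyl)benzamide, CC(C)(C)N(Cl)C(=O)c1cc(C(F)(F)F)cc(C(F)(F)F)c1
Why: Site-selective radical C–H chlorination with an N-chloroamide, in which the bulky amidyl radical should abstract hydrogen at C2 (ring B is deactivated by the ketone and ester, C1, C3 and C18 are shielded by the quaternary carbons) and chlorine is delivered to the C2 radical on the equatorial α-face, away from the two syn-axial methyls.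

Step 12
Reactants: 15 methyl 2α-chloro-18-(tert-butyldimethylsilyloxy)-8-oxo-13,14,15,16,17-pentanorlabdan-12-oate
Product: 16 methyl 2α-chloro-18-(tert-butyldimethylsilyloxy)-13,14,15,16-tetranorlabd-8(17)-en-12-oate
Conditions: Ph3PCH3Br, KOtBu, THF, 0 °C; then 15, rt to 50 °C
Reagents that add atoms: methyltriphenylphosphonium bromide, C[P+](c1ccccc1)(c1ccccc1)c1ccccc1.[Br-]
Why: Wittig methylenation of the C8 ketone installs C17; C9 keeps its thermodynamically preferred equatorial configuration under the basic conditions.

Step 13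
Reactants: 16 methyl 2α-chloro-18-(tert-butyldimethylsilyloxy)-13,14,15,16-tetranorlabd-8(17)-en-12-oate
Product: 17 2α-chloro-18-(tert-butyldimethylsilyloxy)-13,14,15,16-tetranorlabd-8(17)-en-12-al
Conditions: i-Bu2AlH (1.1 equiv), CH2Cl2, −78 °C; aqueous potassium sodium tartrate
Reagents that add atoms: none
Why: Half-reduction of the methyl ester to the aldehyde through the aluminium hemiacetal that is stable at −78 °C.

Step 14
Reactants: 18 (R)-4-benzyl-1,3-oxazolidin-2-one; 19 methyl 4-chloro-4-oxobutanoate
Product: 20 methyl 4-[(4R)-4-benzyl-2-oxo-1,3-oxazolidin-3-yl]-4-oxobutanoate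
Conditions: n-BuLi, THF, −78 °C; then 19, −78 to 0 °C
Reagents that add atoms: none
Why: N-acylation of the lithiated oxazolidinone with the acid chloride gives the aldol donor that carries C13–C16.

Step 15
Reactants: 17 2α-chloro-18-(tert-butyldimethylsilyloxy)-13,14,15,16-tetranorlabd-8(17)-en-12-al; 20 methyl 4-[(4R)-4-benzyl-2-oxo-1,3-oxazolidin-3-yl]-4-oxobutanoate
Product: 21 syn-aldol adduct, (12S,13R)-β-hydroxy imide with the CH2CO2Me branch on C13 and the (R)-4-benzyloxazolidinone on C16
Conditions: 20, Bu2BOTf, i-Pr2NEt, CH2Cl2, −78 to 0 °C; then 17, −78 to 0 °C; pH 7 buffer, MeOH, 30% H2O2, 0 °C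
Reagents that add atoms: none
Why: Evans syn-aldol reaction, in which the (Z)-boron enolate of the imide reacts through a chair (Zimmerman–Traxler) transition state on the face opposite the benzyl group of the (R)-auxiliary and so should set C13 (R) and C12 (S).

Step 16
Reactants: 21 syn-aldol adduct
Product: 23 18-O-(tert-butyldimethylsilyl)haterumaimide J, via primary amide 22 (not isolated)
Conditions: NH3 (7 M in MeOH), 0 °C to rt
Reagents that add atoms: ammonia, N
Why: Ammonolysis of the methyl ester gives the primary amide, whose nitrogen attacks the activated N-acyloxazolidinone carbonyl in a 5-exo-trig transacylation that releases the auxiliary and closes the succinimide.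

Step 17
Reactants: 23 18-O-(tert-butyldimethylsilyl)haterumaimide J
Product: 24 haterumaimide J
Conditions: HF·pyridine, THF, 0 °C to rt
Reagents that add atoms: none
Why: Fluoride-mediated silyl ether cleavage under mildly acidic conditions, which should leave the β-hydroxy imide, the secondary chloride and the exocyclic alkene untouched.

**Compound list**
1 | methyl 2-oxocyclohexane-1-carboxylate | COC(=O)C1CCCCC1=O | starting material
2 | methyl (S)-1-methyl-2-oxocyclohexane-1-carboxylate | COC(=O)[C@@]1(C)CCCCC1=O | intermediate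
3 | methyl (1S)-1,3-dimethyl-2-oxocyclohexane-1-carboxylate (C3 epimers) | COC(=O)[C@@]1(C)CCCC(C)C1=O | intermediate
4 | methyl (1S,3S)-3-(hydroxymethyl)-1,3-dimethyl-2-oxocyclohexane-1-carboxylate | COC(=O)[C@@]1(C)CCC[C@@](C)(CO)C1=O | intermediate
5 | (1S,5S)-1,5-dimethyl-3-oxabicyclo[3.3.1]nonane-2,9-dione | O=C1OC[C@]2(C)CCC[C@@]1(C)C2=O | intermediate
6 | (1S,5R)-9-(hydroxyimino)-1,5-dimethyl-3-oxabicyclo[3.3.1]nonan-2-one | O=C1OC[C@]2(C)CCC[C@@]1(C)C2=NO | intermediate
7 | (1S,5R)-1,5-dimethyl-9-nitro-3-oxabicyclo[3.3.1]nonan-2-one | O=C1OC[C@]2(C)CCC[C@@]1(C)C2[N+](=O)[O-] | intermediate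
8 | (1S,5R)-1,5-dimethyl-9-nitro-3-oxabicyclo[3.3.1]nonan-2-ol | OC1OC[C@]2(C)CCC[C@@]1(C)C2[N+](=O)[O-] | intermediate
9 | methyl (E)-3-[(1R,3R)-3-(hydroxymethyl)-1,3-dimethyl-2-nitrocyclohexyl]prop-2-enoate | COC(=O)/C=C/[C@@]1(C)CCC[C@@](C)(CO)C1[N+](=O)[O-] | intermediate
10 | methyl (E)-3-[(1R,3R)-3-[(tert-butyldimethylsilyloxy)methyl]-1,3-dimethyl-2-nitrocyclohexyl]prop-2-enoate | COC(=O)/C=C/[C@@]1(C)CCC[C@@](C)(CO[Si](C)(C)C(C)(C)C)C1[N+](=O)[O-] | intermediate
11 | acrolein (prop-2-enal) | C=CC=O | starting material
12 | methyl (E)-3-[(1R,3R)-3-[(tert-butyldimethylsilyloxy)methyl]-1,3-dimethyl-2-nitro-2-(3-oxopropyl)cyclohexyl]prop-2-enoate | COC(=O)/C=C/[C@@]1(C)CCC[C@@](C)(CO[Si](C)(C)C(C)(C)C)C1(CCC=O)[N+](=O)[O-] | intermediate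
13 | methyl 18-(tert-butyldimethylsilyloxy)-5-nitro-8-oxo-13,14,15,16,17-pentanorlabdan-12-oate (mixture at C5 and C9) | O=C1CCC2([N+](=O)[O-])[C@](C)(CO[Si](C)(C)C(C)(C)C)CCC[C@]2(C)C1CC(=O)OC | intermediate
14 | methyl 18-(tert-butyldimethylsilyloxy)-8-oxo-13,14,15,16,17-pentanorlabdan-12-oate | O=C1CC[C@H]2[C@](C)(CO[Si](C)(C)C(C)(C)C)CCC[C@]2(C)[C@H]1CC(=O)OC | intermediate
15 | methyl 2α-chloro-18-(tert-butyldimethylsilyloxy)-8-oxo-13,14,15,16,17-pentanorlabdan-12-oate | O=C1CC[C@H]2[C@](C)(CO[Si](C)(C)C(C)(C)C)C[C@H](Cl)C[C@]2(C)[C@H]1CC(=O)OC | intermediate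
16 | methyl 2α-chloro-18-(tert-butyldimethylsilyloxy)-13,14,15,16-tetranorlabd-8(17)-en-12-oate | C=C1CC[C@H]2[C@](C)(CO[Si](C)(C)C(C)(C)C)C[C@H](Cl)C[C@]2(C)[C@H]1CC(=O)OC | intermediate
17 | 2α-chloro-18-(tert-butyldimethylsilyloxy)-13,14,15,16-tetranorlabd-8(17)-en-12-al | C=C1CC[C@H]2[C@](C)(CO[Si](C)(C)C(C)(C)C)C[C@H](Cl)C[C@]2(C)[C@H]1CC=O | intermediate
18 | (R)-4-benzyl-1,3-oxazolidin-2-one | O=C1N[C@H](Cc2ccccc2)CO1 | starting material
19 | methyl 4-chloro-4-oxobutanoate | COC(=O)CCC(Cl)=O | starting material
20 | methyl 4-[(4R)-4-benzyl-2-oxo-1,3-oxazolidin-3-yl]-4-oxobutanoate | COC(=O)CCC(=O)N1[C@H](Cc2ccccc2)COC1=O | intermediate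
21 | syn-aldol adduct, (12S,13R)-β-hydroxy imide (methyl ester on C15, (R)-4-benzyloxazolidinone on C16, 18-O-TBS, 2α-Cl) | C=C1CC[C@H]2[C@](C)(CO[Si](C)(C)C(C)(C)C)C[C@H](Cl)C[C@]2(C)[C@H]1C[C@H](O)[C@@H](CC(=O)OC)C(=O)N3[C@H](Cc4ccccc4)COC3=O | intermediate
22 | primary amide of 21 (CONH2 on C15, acyl oxazolidinone on C16) | C=C1CC[C@H]2[C@](C)(CO[Si](C)(C)C(C)(C)C)C[C@H](Cl)C[C@]2(C)[C@H]1C[C@H](O)[C@@H](CC(N)=O)C(=O)N3[C@H](Cc4ccccc4)COC3=O | intermediate
23 | 18-O-(tert-butyldimethylsilyl)haterumaimide J | C=C1CC[C@H]2[C@](C)(CO[Si](C)(C)C(C)(C)C)C[C@H](Cl)C[C@]2(C)[C@H]1C[C@H](O)[C@H]1CC(=O)NC1=O | intermediate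
24 | haterumaimide J | C=C1CC[C@H]2[C@](C)(CO)C[C@H](Cl)C[C@]2(C)[C@H]1C[C@H](O)[C@H]1CC(=O)NC1=O | target

Total steps: 17. Longest linear sequence: 16 steps (steps 1–13 and 15–17; step 14 is the convergent branch).

**Steps most likely to fail**

Step 9. The one-flask union may stall through slow carbon–carbon bond formation at the congested nitronate carbon while acrolein oligomerises, or through base-mediated enolate cyclisation of the aldehyde before the carbene engages it. The fallback makes the two bonds in separate known operations, setting out from 10. Tsuji–Trost allylation of the nitronate (allyl methyl carbonate, Pd(PPh3)4, THF, rt) would give methyl (E)-3-[(1R,3R)-2-allyl-3-[(tert-butyldimethylsilyloxy)methyl]-1,3-dimethyl-2-nitrocyclohexyl]prop-2-enoate F1. Aldehyde-selective Wacker oxidation of its terminal alkene (PdCl2(PhCN)2, CuCl2·2H2O, AgNO2, O2, t-BuOH/MeNO2) would give aldehyde 12, now isolated and purified. The Stetter cyclisation run on its own (same triazolium salt, i-Pr2NEt, toluene, 40 °C) would return the route at 13.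

Step 5. Oxygen transfer to the hindered oxime nitrogen may be slow, so that hydrolysis back to the ketone or acid-promoted fragmentation of the oxime competes in warm acetic acid. The fallback sets out from 6: hydrogenation over Raney Ni (H2, EtOH, rt) would give (1S,5R)-9-amino-1,5-dimethyl-3-oxabicyclo[3.3.1]nonan-2-one F2, and oxidation of the primary amine to the nitro group with m-CPBA (1,2-dichloroethane, reflux) would return the route at 7.

Step 11. Hydrogen abstraction may occur at competing sites (next to the silyl ether oxygen, at C6 or at tertiary C–H bonds), or the ketone may be chlorinated through its enol. The fallback sets out from 14 and replaces direct chlorination by oxidation, reduction and substitution. Iron-catalysed methylene oxidation ([Fe(S,S-PDP)(MeCN)2](SbF6)2, H2O2, AcOH, MeCN, rt) would give methyl 18-(tert-butyldimethylsilyloxy)-2,8-dioxo-13,14,15,16,17-pentanorlabdan-12-oate F3. Reduction of the less hindered C2 ketone from the α-face (LiBH(s-Bu)3, THF, −78 °C) would give methyl 18-(tert-butyldimethylsilyloxy)-2β-hydroxy-8-oxo-13,14,15,16,17-pentanorlabdan-12-oate F4. Appel chlorination with inversion (PPh3, CCl4, reflux) would return the route at 15.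

Further compounds
F1 | step 9 | methyl (E)-3-[(1R,3R)-2-allyl-3-[(tert-butyldimethylsilyloxy)methyl]-1,3-dimethyl-2-nitrocyclohexyl]prop-2-enoate | COC(=O)/C=C/[C@@]1(C)CCC[C@@](C)(CO[Si](C)(C)C(C)(C)C)C1(CC=C)[N+](=O)[O-]
F2 | step 5 | (1S,5R)-9-amino-1,5-dimethyl-3-oxabicyclo[3.3.1]nonan-2-one | O=C1OC[C@]2(C)CCC[C@@]1(C)C2N
F3 | step 11 | methyl 18-(tert-butyldimethylsilyloxy)-2,8-dioxo-13,14,15,16,17-pentanorlabdan-12-oate | O=C1CC[C@H]2[C@](C)(CO[Si](C)(C)C(C)(C)C)CC(=O)C[C@]2(C)[C@H]1CC(=O)OC
F4 | step 11 | methyl 18-(tert-butyldimethylsilyloxy)-2β-hydroxy-8-oxo-13,14,15,16,17-pentanorlabdan-12-oate | O=C1CC[C@H]2[C@](C)(CO[Si](C)(C)C(C)(C)C)C[C@@H](O)C[C@]2(C)[C@H]1CC(=O)OC
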